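# Proposed total synthesis of tridepside CNP0514431.0 (17) by growing each aromatic ring on a preformed but-2-ynoate ester

## The problem

Target 17 is a linear tridepside of three orsellinate rings: ring A (free resorcinol end), ring B (middle) and ring C (methyl ester end). In each ring C1 bears the carbonyl carbon, C2 and C4 bear oxygen, C6 bears CH3, and C3 and C5 bear H. The rings are joined by two aryl ester bonds, A–C(=O)–O–C4(B) and B–C(=O)–O–C4(C).

There is no stereocentre, axis or configured double bond, so nothing has to be set or relayed. The difficulty lies in connectivity and in telling like groups apart.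

All three carbonyl carbons hang on a C1 flanked by C2–O and C6–CH3, so every ester is a 2,6-disubstituted benzoate. Such esters form slowly from a weakly nucleophilic phenol and cannot be unmasked by saponification once a depside bond is present.

Six ring oxygens on three nearly identical rings must end in three states: OCH3 at C2 of B and C, acyl at C4 of B and C, and free OH at C2 and C4 of A. The depside bonds are activated aryl esters that hydroxide, alkoxide, amines and hot alcohols cleave or scramble. Late steps must therefore be neutral or weakly acidic, and the free resorcinol of ring A normally costs protecting groups.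

The repeat itself opens another way. In every ring the unit C(=O)–C1–C6–CH3 is the carbon chain of but-2-ynoic acid 8. The unit C2(O)–C3(H)–C4(O)–C5(H) is the dienol form of a cyclic 1,3-diketone such as dimedone 1, with donor and acceptor positions matched. Each ring can thus be grown by [4+2] addition onto an ester bond that is already in place.

## Retrosynthesis

**Ring A, bonds C1–C2 and C5–C6 (17 to 13 + 14).**
- The neighbouring cut, the A–B ester C(=O)–O bond, would ask a phenol to attack a carbonyl between two ortho substituents and would need ring A with both OH groups masked.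
- Cutting two ring bonds instead leaves that ester bond intact. Ring A becomes the triple bond of but-2-ynoate 13 plus the C4O2 diene 14.
- Compound 13 lacks one ring, both free OH groups and every protecting-group question of 17.
- The forward reaction is a Diels–Alder addition to adduct 15, followed by loss of its CH2–CMe2 bridge. It must join the oxygen-bearing diene terminus to the carbonyl-bearing alkyne carbon and must run without acid, base or nucleophile. It must also end in silyl ethers (16) that fall off under conditions harmless to aryl esters.

**The ynoate ester bond (13 to 12 + 8).**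
- The C(=O)–O bond between C4–O of ring B and the butynoyl carbon is cut.
- This carbonyl is flanked by a linear sp carbon, not by two ortho groups, so the ester bond that is hard to make in 17 is made while it is still easy.
- Phenol 12 has a single free OH, so no selectivity is asked. Only a mild carbodiimide coupling that spares the B–C depside bond is needed.

**Ring B, bonds C1–C2 and C5–C6 (12 to 9 + 3).**
- This is the same cut as for ring A, with one change in the diene: 3 carries OCH3 on the terminal carbon and OSiMe3 on the inner carbon.
- Via adduct 10 and silyl ether 11, the reaction should deliver C2–OCH3 and C4–OH already told apart. A cut at the B–C ester bond would have to secure this by benzylation, methylation of a hydrogen-bonded OH and saponification.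
- The phenol set free is exactly the nucleophile of the next cycle. Compound 9 is one ring simpler than 12.

**Ring C and its ynoate (9 to 7 + 8; 7 to 4 + 3).**
- The ester bond of 9 is cut as before.
- Ring C of phenol 7 is opened at C1–C2 and C5–C6 to the commercial methyl but-2-ynoate 4 and the same diene 3 (via 5 and 6).
- The methyl ester of the target is bought with 4 and never touched again. This smallest case also rehearses the benzannulation.

**The two dienes (3 and 14 to 1).**
- Only O–Si and O–CH3 bonds are cut.
- Dimedone 1 gives 14 by double O-silylation. It gives 3 by O-methylation to vinylogous ester 2 followed by kinetic enol silylation.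
- The gem-dimethyl group is not waste: it makes the bridge that leaves in the aromatisation a better leaving alkene.
- One diketone thus supplies C2–C5 of all three rings, and the group placed on its oxygen (CH3 or SiMe3) decides OCH3 against OH in the product.

## Roads not taken

**Alternative 1:** the cut most chemists would draw first.
- *Cut:* both depside C(=O)–O bonds, giving three preformed orsellinate units.
- *Forward key step:* carbodiimide or mixed-anhydride esterification of a phenol by an O-protected 2,6-disubstituted benzoic acid, run twice, with a hydrogenolysis after each.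
- *Weak points:* every unit would pass through a benzyl ether such as methyl 4-(benzyloxy)-2-hydroxy-6-methylbenzoate A1. Its hydrogen-bonded C2–OH then has to be methylated, and its doubly flanked ester has to be saponified under forcing base.
- *Why the chosen plan is better:* both couplings of this alternative take place at the most hindered carbon of the molecule, and more operations go into benzyl groups and ester hydrolysis than into bond formation. The chosen plan makes each ester bond at an unhindered carbonyl, lets the diene write the oxygen pattern, and uses no protecting group beyond transient silyl ethers.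

**Alternative 2:** a polyketide-type cut.
- *Cut:* the depside C(=O)–O bond together with ring bond C1–C6 of the acyl ring.
- *Forward key step:* thermolysis of 6-(2,4-dioxopentyl)-2,2-dimethyl-4H-1,3-dioxin-4-one A2 to an acylketene, which phenol 7 traps as aryl 3,5,7-trioxooctanoate A3. Aldol closure and dehydration then give resorcylate A4.
- *Weak points:* the step is attractive for ring A, but A4 leaves both OH groups of ring B free. The less reactive, hydrogen-bonded one would have to be methylated and the other acylated, which brings back differentiation steps.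
- *Further weak points:* A3 carries an aryloxide leaving group, so lactonisation with expulsion of the phenol competes with the C–C aldol closure. The base used for aromatisation threatens depside bonds, and A2 itself needs strong-base Claisen chemistry.
- *Why the chosen plan is better:* it covers all three rings with one reaction type under neutral conditions.

**Alternative 3:** a carbonylative cut.
- *Cut:* the two aryl–carbonyl bonds C1–C(=O) of rings A and B.
- *Forward key step:* palladium-catalysed three-component aryloxycarbonylation of an aryl iodide such as 5-(benzyloxy)-2-iodo-1-methoxy-3-methylbenzene A5 with phenol 7.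
- *Weak points:* the iodide is electron-rich and 2,6-disubstituted, so oxidative addition and capture of the crowded acylpalladium by a weak phenol nucleophile are both slow. The base needed endangers the ester being formed.
- *Further weak points:* A5 is hard to obtain pure, because the two ring positions next to CH3 in its parent diether are nearly equal towards iodination. Benzyl groups are still required.
- *Why the chosen plan is better:* it needs neither a regioselective arene functionalisation nor a protecting group.

Key step: step 8

Assumption: the SMILES of the target contains no stereocentre, stereogenic axis or configured double bond, so the "single enantiomer" asked for is the achiral compound itself. The bicyclic adducts 5, 10 and 15 are racemic and transient.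

## Route

Step 1
Reactants: 1 dimedone (5,5-dimethylcyclohexane-1,3-dione)
Product: 2 3-methoxy-5,5-dimethylcyclohex-2-en-1-one
Conditions: MeOH, cat. p-TsOH, reflux, 3 Å molecular sieves (Soxhlet)
Reagents that add atoms: methanol, CO
Why: Acid-catalysed O-alkylation of a cyclic 1,3-diketone to its vinylogous ester; the symmetry of 1 allows only one product and removal of water drives the equilibrium.

Step 2
Reactants: 2 3-methoxy-5,5-dimethylcyclohex-2-en-1-one
Product: 3 1-methoxy-5,5-dimethyl-3-(trimethylsilyloxy)cyclohexa-1,3-diene
Conditions: LDA (commercial solution, 1.1 equiv), THF, −78 °C; TMSCl (1.2 equiv), −78 °C to rt; non-aqueous work-up (pentane, filtration), bulb-to-bulb distillation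
Reagents that add atoms: chlorotrimethylsilane, C[Si](C)(C)Cl
Why: Kinetic α′-deprotonation of a vinylogous ester (the enolisation used in Stork–Danheiser alkylation) gives the cross-conjugated enolate, and O-silylation fixes it as the diene with OCH3 on a terminal and OSiMe3 on an inner carbon.

Step 3
Reactants: 4 methyl but-2-ynoate, 3 1-methoxy-5,5-dimethyl-3-(trimethylsilyloxy)cyclohexa-1,3-diene
Product: 7 methyl 4-hydroxy-2-methoxy-6-methylbenzoate, via bicyclooctadiene adduct 5 (not isolated), via aryl silyl ether 6 (not isolated)
Conditions: 4 (1.5 equiv), neat, base-washed sealed tube, 150–160 °C; then 1 M HCl, THF, 0 °C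
Reagents that add atoms: none
Why: Alder–Rickert reaction of a β-alkyl ynoate with a 1,3-dioxygenated cyclohexa-1,3-diene: the unsubstituted diene terminus bonds to the methyl-bearing alkyne carbon and the OCH3-bearing terminus to the ester-bearing carbon, 5 loses 2-methylpropene, and dilute acid frees the C4–OH of 6.

Step 4
Reactants: 7 methyl 4-hydroxy-2-methoxy-6-methylbenzoate, 8 but-2-ynoic acid
Product: 9 methyl 4-(but-2-ynoyloxy)-2-methoxy-6-methylbenzoate
Conditions: DCC (1.1 equiv), DMAP (5 mol %), CH2Cl2, 0 °C to rt
Reagents that add atoms: none
Why: Steglich esterification, the usual way to aryl but-2-ynoates; the acyl carbon is unhindered and 7 has only one OH.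

Step 5
Reactants: 9 methyl 4-(but-2-ynoyloxy)-2-methoxy-6-methylbenzoate, 3 1-methoxy-5,5-dimethyl-3-(trimethylsilyloxy)cyclohexa-1,3-diene
Product: 12 methyl 4-[(4-hydroxy-2-methoxy-6-methylbenzoyl)oxy]-2-methoxy-6-methylbenzoate, via bicyclooctadiene adduct 10 (not isolated), via didepside silyl ether 11 (not isolated)
Conditions: 3 (2–3 equiv), neat, base-washed sealed tube, 150 °C; then 1 M HCl, THF, 0 °C
Reagents that add atoms: none
Why: Same Alder–Rickert reaction as in step 3, now on an aryl ynoate whose lower LUMO should help; it builds ring B with C2–OCH3 and C4–OH already differentiated and turns the slim ynoate ester into the hindered B–C depside bond under neutral conditions that spare the methyl ester and aryl ethers.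

Step 6
Reactants: 12 methyl 4-[(4-hydroxy-2-methoxy-6-methylbenzoyl)oxy]-2-methoxy-6-methylbenzoate, 8 but-2-ynoic acid
Product: 13 methyl 4-{[4-(but-2-ynoyloxy)-2-methoxy-6-methylbenzoyl]oxy}-2-methoxy-6-methylbenzoate
Conditions: DCC (1.2 equiv), DMAP (5 mol %), CH2Cl2, 0 °C to rt
Reagents that add atoms: none
Why: Steglich esterification of the only free OH; the 2,6-disubstituted B–C depside carbonyl is shielded from DMAP and survives, as it does in carbodiimide couplings of depsides in general.

Step 7
Reactants: 1 dimedone (5,5-dimethylcyclohexane-1,3-dione)
Product: 14 5,5-dimethyl-1,3-bis(trimethylsilyloxy)cyclohexa-1,3-diene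
Conditions: TMSOTf (2.2 equiv), Et3N (3 equiv), Et2O, 0 °C to rt; separation of the salt layer, distillation
Reagents that add atoms: trimethylsilyl trifluoromethanesulfonate, C[Si](C)(C)OS(=O)(=O)C(F)(F)F
Why: Double soft enolisation and O-silylation of a 1,3-diketone with silyl triflate and amine; because of the symmetry of 1, deprotonation at either flank of the first-formed silyloxyenone gives the same diene.

Step 8
Reactants: 13 methyl 4-{[4-(but-2-ynoyloxy)-2-methoxy-6-methylbenzoyl]oxy}-2-methoxy-6-methylbenzoate, 14 5,5-dimethyl-1,3-bis(trimethylsilyloxy)cyclohexa-1,3-diene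
Product: 17 methyl 4-({4-[(2,4-dihydroxy-6-methylbenzoyl)oxy]-2-methoxy-6-methylbenzoyl}oxy)-2-methoxy-6-methylbenzoate, via bicyclooctadiene adduct 15 (not isolated), via tridepside bis-silyl ether 16 (not isolated)
Conditions: 14 (3 equiv), neat, base-washed sealed tube, 145–150 °C; then 1 M HCl, THF, 0 °C
Reagents that add atoms: none
Why: Alder–Rickert reaction (Diels–Alder addition, then retro-Diels–Alder loss of an alkene), closest in kind to the known benzannulation of β-alkyl alkynoate esters and macrocyclic ynoates with 1,3-bis(silyloxy)cyclohexa-1,3-dienes. The s-cis-locked diene 14 adds suprafacially across the triple bond of 13 in an intermolecular, concerted but asynchronous [4+2] closure that makes bonds C5–C6 and C1–C2 of ring A and gives bicyclo[2.2.2]octadiene 15. Both silyloxy groups of 14 put the largest HOMO coefficient on its unsubstituted terminus C4 and the ester puts the largest LUMO coefficient on the methyl-bearing alkyne carbon, so C4 bonds there and the oxygenated terminus C1 bonds to the carbonyl-bearing carbon, which places O ortho and para and CH3 ortho to the acyl group as in ring A. At the reaction temperature 15 expels its CH2–CMe2 bridge as 2-methylpropene; escape of the gas and the gain of aromaticity make the sequence irreversible, and since no oxygen leaving group is involved both ring oxygens are kept. The two bridgehead stereocentres of 15 form as a racemate and are erased in the cycloreversion, so no stereocontrol is needed. Chemoselectivity rests on the substrate: the ynoate is the only low-LUMO 2π unit of 13, its aryl ester makes it a better dienophile than an alkyl ynoate, and the neutral aprotic melt leaves the B–C depside bond, the ynoate ester itself, the methyl ester and the aryl methyl ethers alone. Dilute acid then cleaves the two aryl O–SiMe3 bonds of 16 under conditions that aryl esters tolerate, so the resorcinol of ring A appears only in the last operation and never needs a protecting group.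

## Compound list

1 | dimedone (5,5-dimethylcyclohexane-1,3-dione) | CC1(C)CC(=O)CC(=O)C1 | starting material
2 | 3-methoxy-5,5-dimethylcyclohex-2-en-1-one | COC1=CC(=O)CC(C)(C)C1 | intermediate
3 | 1-methoxy-5,5-dimethyl-3-(trimethylsilyloxy)cyclohexa-1,3-diene | COC1=CC(O[Si](C)(C)C)=CC(C)(C)C1 | intermediate
4 | methyl but-2-ynoate | CC#CC(=O)OC | starting material
5 | methyl 1-methoxy-3,8,8-trimethyl-5-(trimethylsilyloxy)bicyclo[2.2.2]octa-2,5-diene-2-carboxylate (racemic, one enantiomer drawn, not isolated) | CO[C@@]12CC(C)(C)[C@@H](C(O[Si](C)(C)C)=C1)C(C)=C2C(=O)OC | intermediate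
6 | methyl 2-methoxy-6-methyl-4-(trimethylsilyloxy)benzoate (not isolated) | COC(=O)c1c(C)cc(O[Si](C)(C)C)cc1OC | intermediate
7 | methyl 4-hydroxy-2-methoxy-6-methylbenzoate | COC(=O)c1c(C)cc(O)cc1OC | intermediate
8 | but-2-ynoic acid | CC#CC(=O)O | starting material
9 | methyl 4-(but-2-ynoyloxy)-2-methoxy-6-methylbenzoate | COC(=O)c1c(C)cc(OC(=O)C#CC)cc1OC | intermediate
10 | 3-methoxy-4-(methoxycarbonyl)-5-methylphenyl 1-methoxy-3,8,8-trimethyl-5-(trimethylsilyloxy)bicyclo[2.2.2]octa-2,5-diene-2-carboxylate (racemic, one enantiomer drawn, not isolated) | CO[C@@]12CC(C)(C)[C@@H](C(O[Si](C)(C)C)=C1)C(C)=C2C(=O)Oc1cc(C)c(C(=O)OC)c(OC)c1 | intermediate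
11 | methyl 2-methoxy-4-{[2-methoxy-6-methyl-4-(trimethylsilyloxy)benzoyl]oxy}-6-methylbenzoate (not isolated) | COC(=O)c1c(C)cc(OC(=O)c2c(C)cc(O[Si](C)(C)C)cc2OC)cc1OC | intermediate
12 | methyl 4-[(4-hydroxy-2-methoxy-6-methylbenzoyl)oxy]-2-methoxy-6-methylbenzoate | COC(=O)c1c(C)cc(OC(=O)c2c(C)cc(O)cc2OC)cc1OC | intermediate
13 | methyl 4-{[4-(but-2-ynoyloxy)-2-methoxy-6-methylbenzoyl]oxy}-2-methoxy-6-methylbenzoate | COC(=O)c1c(C)cc(OC(=O)c2c(C)cc(OC(=O)C#CC)cc2OC)cc1OC | intermediate
14 | 5,5-dimethyl-1,3-bis(trimethylsilyloxy)cyclohexa-1,3-diene | C[Si](C)(C)OC1=CC(O[Si](C)(C)C)=CC(C)(C)C1 | intermediate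
15 | 3-methoxy-4-{[3-methoxy-4-(methoxycarbonyl)-5-methylphenoxy]carbonyl}-5-methylphenyl 3,8,8-trimethyl-1,5-bis(trimethylsilyloxy)bicyclo[2.2.2]octa-2,5-diene-2-carboxylate (racemic, one enantiomer drawn, not isolated) | C[Si](C)(C)O[C@@]12CC(C)(C)[C@@H](C(O[Si](C)(C)C)=C1)C(C)=C2C(=O)Oc1cc(C)c(C(=O)Oc2cc(C)c(C(=O)OC)c(OC)c2)c(OC)c1 | intermediate
16 | 2,4-bis(O-trimethylsilyl) ether of 17 (both OH groups of ring A silylated, not isolated) | COC(=O)c1c(C)cc(OC(=O)c2c(C)cc(OC(=O)c3c(C)cc(O[Si](C)(C)C)cc3O[Si](C)(C)C)cc2OC)cc1OC | intermediate
17 | methyl 4-({4-[(2,4-dihydroxy-6-methylbenzoyl)oxy]-2-methoxy-6-methylbenzoyl}oxy)-2-methoxy-6-methylbenzoate (CNP0514431.0) | COC(=O)c1c(C)cc(OC(=O)c2c(C)cc(OC(=O)c3c(C)cc(O)cc3O)cc2OC)cc1OC | target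

## Step count and risks

Total step count: 8. Longest linear sequence: 7 (steps 1, 2, 3, 4, 5, 6, 8); step 7 is a one-step side branch.

**Step 8 (key step).**
- *Risk:* the cycloaddition may be too slow. A β-methyl ynoate is a reluctant dienophile, and the bond to its methyl-bearing carbon has to form next to the CMe2 group of 14. Thermal decay of the diene (silyl transfer, adventitious hydrolysis) may therefore outrun the addition, and the same crowding could erode the regiocontrol.
- *Fallback, from 12 back to 17:* ring A is brought in preformed. Commercial methyl 2,4-dihydroxy-6-methylbenzoate is benzylated twice (BnBr, K2CO3, DMF) to methyl 2,4-bis(benzyloxy)-6-methylbenzoate F1. KOH in aqueous DMSO at reflux saponifies it to 2,4-bis(benzyloxy)-6-methylbenzoic acid F2. The acid is joined to phenol 12 with trifluoroacetic anhydride in toluene to give the dibenzyl ether of the target F3. Hydrogenolysis (H2, Pd/C, EtOAc) gives 17.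

**Step 5.**
- *Risk:* the same slowness applies. In addition, traces of acid at 150 °C may shift the double bonds of diene 3. That would exchange the positions of OCH3 and OSiMe3 in the diene and write the wrong oxygen pattern into ring B.
- *Fallback, from 7 back to 12:* one portion of 7 is benzylated to methyl 4-(benzyloxy)-2-methoxy-6-methylbenzoate F4 and saponified to 4-(benzyloxy)-2-methoxy-6-methylbenzoic acid F5. The acid is coupled with a second portion of 7 (trifluoroacetic anhydride, toluene) to the benzyl-protected didepside F6. Hydrogenolysis gives 12.

**Step 6.**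
- *Risk:* phenol 12 is a weak nucleophile, and activated but-2-ynoic acid is prone to conjugate addition of DMAP or phenol, to isomerisation to the allenoate and to O-to-N acyl shift in the isourea.
- *Fallback, from 12 back to 13:* the C4 unit is put on as a ketene and the triple bond is made afterwards. Heating 12 with 2,2,6-trimethyl-4H-1,3-dioxin-4-one in xylene (acetylketene trapping, neutral) gives aryl acetoacetate F7. Tf2O, LiOTf and Et3N in CH2Cl2 give the (Z)-enol triflate F8, whose H and OTf are anti. Elimination with further amine base gives 13.

**Step 2.**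
- *Risk:* proton exchange may equilibrate the kinetic cross-conjugated enolate to the extended one before silylation, which would place Si and CH3 on the wrong oxygens. Hydrolysis of the diene during isolation is a further risk.
- *Fallback, from 4 back to 6 and so to 7:* an open-chain diene is used whose oxygen pattern is fixed by its skeleton.
  - Acetyl chloride and 1,1-dichloroethene (AlCl3, then loss of HCl) give 4,4-dichlorobut-3-en-2-one F9.
  - NaOMe in MeOH gives 4,4-dimethoxybut-3-en-2-one F10, which can enolise only at its CH3 group.
  - TMSCl, Et3N and cat. ZnCl2 give 1,1-dimethoxy-3-(trimethylsilyloxy)buta-1,3-diene F11.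
  - Its Diels–Alder adduct with 4, methyl 6,6-dimethoxy-2-methyl-4-(trimethylsilyloxy)cyclohexa-1,4-diene-1-carboxylate F12, aromatises by loss of methanol instead of by cycloreversion and gives 6.
  - The acid work-up of step 3 turns 6 into 7. The same reagent can replace 3 in step 5.

## Further compounds

F1 | step 8 | methyl 2,4-bis(benzyloxy)-6-methylbenzoate | COC(=O)c1c(C)cc(OCc2ccccc2)cc1OCc1ccccc1
F2 | step 8 | 2,4-bis(benzyloxy)-6-methylbenzoic acid | OC(=O)c1c(C)cc(OCc2ccccc2)cc1OCc1ccccc1
F3 | step 8 | methyl 4-({4-{[2,4-bis(benzyloxy)-6-methylbenzoyl]oxy}-2-methoxy-6-methylbenzoyl}oxy)-2-methoxy-6-methylbenzoate | COC(=O)c1c(C)cc(OC(=O)c2c(C)cc(OC(=O)c3c(C)cc(OCc4ccccc4)cc3OCc3ccccc3)cc2OC)cc1OC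
F4 | step 5 | methyl 4-(benzyloxy)-2-methoxy-6-methylbenzoate | COC(=O)c1c(C)cc(OCc2ccccc2)cc1OC
F5 | step 5 | 4-(benzyloxy)-2-methoxy-6-methylbenzoic acid | OC(=O)c1c(C)cc(OCc2ccccc2)cc1OC
F6 | step 5 | methyl 4-{[4-(benzyloxy)-2-methoxy-6-methylbenzoyl]oxy}-2-methoxy-6-methylbenzoate | COC(=O)c1c(C)cc(OC(=O)c2c(C)cc(OCc3ccccc3)cc2OC)cc1OC
F7 | step 6 | methyl 2-methoxy-4-({2-methoxy-6-methyl-4-[(3-oxobutanoyl)oxy]benzoyl}oxy)-6-methylbenzoate | COC(=O)c1c(C)cc(OC(=O)c2c(C)cc(OC(=O)CC(C)=O)cc2OC)cc1OC
F8 | step 6 | (Z)-enol triflate of F7, the 4-{[(2Z)-3-(trifluoromethylsulfonyloxy)but-2-enoyl]oxy} didepside | COC(=O)c1c(C)cc(OC(=O)c2c(C)cc(OC(=O)/C=C(/C)OS(=O)(=O)C(F)(F)F)cc2OC)cc1OC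
F9 | step 2 | 4,4-dichlorobut-3-en-2-one | CC(=O)C=C(Cl)Cl
F10 | step 2 | 4,4-dimethoxybut-3-en-2-one | CC(=O)C=C(OC)OC
F11 | step 2 | 1,1-dimethoxy-3-(trimethylsilyloxy)buta-1,3-diene | COC(OC)=CC(=C)O[Si](C)(C)C
F12 | step 2 | methyl 6,6-dimethoxy-2-methyl-4-(trimethylsilyloxy)cyclohexa-1,4-diene-1-carboxylate | COC(=O)C1=C(C)CC(O[Si](C)(C)C)=CC1(OC)OC
A1 | alternative 1 | methyl 4-(benzyloxy)-2-hydroxy-6-methylbenzoate | COC(=O)c1c(C)cc(OCc2ccccc2)cc1O
A2 | alternative 2 | 6-(2,4-dioxopentyl)-2,2-dimethyl-4H-1,3-dioxin-4-one | CC(=O)CC(=O)CC1=CC(=O)OC(C)(C)O1
A3 | alternative 2 | methyl 2-methoxy-6-methyl-4-[(3,5,7-trioxooctanoyl)oxy]benzoate | COC(=O)c1c(C)cc(OC(=O)CC(=O)CC(=O)CC(C)=O)cc1OC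
A4 | alternative 2 | methyl 4-[(2,4-dihydroxy-6-methylbenzoyl)oxy]-2-methoxy-6-methylbenzoate | COC(=O)c1c(C)cc(OC(=O)c2c(C)cc(O)cc2O)cc1OC
A5 | alternative 3 | 5-(benzyloxy)-2-iodo-1-methoxy-3-methylbenzene | COc1cc(OCc2ccccc2)cc(C)c1I
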